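## Retrosynthetic overview

1. Target 22 ⇒ 4-ketone 21 (C4=C18 by late methylenation) ⇒ carbinol 19 (hydroxyl-directed C6 reduction, then acetylation).
2. Key disconnection C11–C12: decalin aldehyde 16 + 4-(bromomethyl)butenolide 17, joined by a cathodic, zinc-anode vinylogous Reformatsky coupling that also sets C11; the butenolide ring arrives preformed.
3. 7α,8α-Diol from enone 13 by α-face osmylation; enone from silyl enol ether 12 (Saegusa).
4. Rings A and B are formed together by an intramolecular Diels–Alder reaction of silyl dienol ether 11 (C5–C10 and C8–C9; C5, C9, C10 set under control of C1).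
5. Acyclic precursor 10 from the L-glutamic-acid-derived lactone 1 (C1, the only purchased stereocentre), (E)-hex-4-en-3-one 3 (Claisen, C4–C5) and ylide 8 (Wittig, C9=C10).

Assumption: decalin compounds carry clerodane numbering (C1–C10 ring carbons, C11–C16 side chain, C17/C19/C20 = methyls on C8/C5/C9, C18 = exocyclic CH2); α is the face of H-10, β the face of the C19/C20 methyls; β-diketones are drawn in the keto form and carried as C5-epimer/enol mixtures.

## Route

Step 1
Reactants: 1 (S)-5-(hydroxymethyl)dihydrofuran-2(3H)-one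
Product: 2 (S)-5-{[(tert-butyldiphenylsilyl)oxy]methyl}dihydrofuran-2(3H)-one
Conditions: TBDPSCl, imidazole, DMF, 0 °C → rt
Reagents that add atoms: tert-butyldiphenylsilyl chloride, CC(C)(C)[Si](Cl)(c1ccccc1)c1ccccc1
Why: Standard silyl ether formation on the primary alcohol; the bulky, migration-resistant silyl group masks the future C10 oxygen through the basic Claisen step and the stereocentre (future C1) is not touched.

Step 2
Reactants: 2 (S)-5-{[(tert-butyldiphenylsilyl)oxy]methyl}dihydrofuran-2(3H)-one; 3 (E)-hex-4-en-3-one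
Product: 5 (2S,8E)-1-[(tert-butyldiphenylsilyl)oxy]-2-hydroxy-6-methyldec-8-ene-5,7-dione, via lithium dienolate 4 (not isolated)
Conditions: 3 (2.3 equiv), LiN(i-Pr)2 (2.3 equiv), THF, −78 °C; then 2, −78 → −20 °C; aq NH4Cl
Reagents that add atoms: none
Why: Crossed Claisen condensation in which the kinetic cross-conjugated enolate of 3 is C-acylated by the lactone carbonyl (C4–C5 bond), the second equivalent of enolate deprotonating the β-diketone so that reaction stops there, while ring opening frees the C1 hydroxyl without touching the stereocentre.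

Step 3
Reactants: 5 (2S,8E)-1-[(tert-butyldiphenylsilyl)oxy]-2-hydroxy-6-methyldec-8-ene-5,7-dione
Product: 6 (2S,8E)-1-[(tert-butyldiphenylsilyl)oxy]-6-methyl-5,7-dioxodec-8-en-2-yl acetate
Conditions: Ac2O, pyridine, CH2Cl2, 0 °C → rt
Reagents that add atoms: acetic anhydride, CC(=O)OC(C)=O
Why: Acetylation of the only alcohol installs the C1 acetate of the target at once and stops hemiketal formation and cyclodehydration of the γ-hydroxy ketone.

Step 4
Reactants: 6 (2S,8E)-1-[(tert-butyldiphenylsilyl)oxy]-6-methyl-5,7-dioxodec-8-en-2-yl acetate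
Product: 7 (2S,8E)-1-hydroxy-6-methyl-5,7-dioxodec-8-en-2-yl acetate
Conditions: HF·pyridine, THF, 0 °C → rt
Reagents that add atoms: none
Why: Fluoride-mediated Si–O cleavage under buffered, non-basic conditions frees the primary alcohol without acetyl migration or retro-Claisen cleavage of the β-diketone.

Step 5
Reactants: 7 (2S,8E)-1-hydroxy-6-methyl-5,7-dioxodec-8-en-2-yl acetate; 8 2-(triphenylphosphoranylidene)propanal
Product: 10 (2E,4S,10E)-2,8-dimethyl-1,7,9-trioxododeca-2,10-dien-4-yl acetate, via α-acetoxy aldehyde 9 (not isolated)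
Conditions: DMP, CH2Cl2, 0 °C; then 8 (1.3 equiv), rt
Reagents that add atoms: none
Why: Dess–Martin oxidation gives the sensitive α-acetoxy aldehyde, which is trapped in the same flask by the stabilised, non-basic ylide in an (E)-selective Wittig olefination without epimerising C1, creating C9=C10 and the aldehyde (C11) that activates the dienophile.

Step 6
Reactants: 10 (2E,4S,10E)-2,8-dimethyl-1,7,9-trioxododeca-2,10-dien-4-yl acetate
Product: 12 1α-acetoxy-6-(tert-butyldimethylsilyloxy)-5β,8α,9β-trimethyl-4-oxo-10α-H-decal-6-ene-9α-carbaldehyde, via silyl dienol ether 11 (not isolated)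
Conditions: TBSOTf, Et3N, CH2Cl2, −78 °C; then PhMe (0.01 M), BHT, 110 °C
Reagents that add atoms: tert-butyldimethylsilyl trifluoromethanesulfonate, CC(C)(C)[Si](C)(C)OS(=O)(=O)C(F)(F)F
Why: O-silylation of the β-diketone gives the (Z)-enol silane (tether carbon C4 outside, C19 methyl inside), a 2-silyloxy diene that undergoes an intramolecular Diels–Alder reaction with the (E)-enal through the endo-CHO, chair-like transition state to form C5–C10 and C8–C9 and the trans-decalin (5β-Me, 10α-H, 9β-Me, 9α-CHO), while allylic 1,3-strain between the C9 methyl and C1 keeps the C1 acetate equatorial so that the purchased stereocentre selects the diene face.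

Step 7
Reactants: 12 1α-acetoxy-6-(tert-butyldimethylsilyloxy)-5β,8α,9β-trimethyl-4-oxo-10α-H-decal-6-ene-9α-carbaldehyde
Product: 13 1α-acetoxy-5β,8,9β-trimethyl-4,6-dioxo-10α-H-decal-7-ene-9α-carbaldehyde
Conditions: Pd(OAc)2 (1.1 equiv), MeCN, rt
Reagents that add atoms: none
Why: Saegusa–Ito oxidation, in which the divalent palladium enolate formed from the silyl enol ether loses H-8 (the only β-hydrogen, C5 being quaternary) to give the C6-keto Δ7 enone regiospecifically and erase the C8 stereocentre.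

Step 8
Reactants: 13 1α-acetoxy-5β,8,9β-trimethyl-4,6-dioxo-10α-H-decal-7-ene-9α-carbaldehyde
Product: 15 1α-acetoxy-7α,8α-dihydroxy-5β,8β,9β-trimethyl-4,6-dioxo-10α-H-decalin-9α-carbaldehyde, via cyclic osmate ester 14 (not isolated)
Conditions: OsO4 (1.1 equiv), pyridine, THF, 0 °C → rt; then aq NaHSO3
Reagents that add atoms: osmium tetroxide, O=[Os](=O)(=O)=O
Why: Stoichiometric osmylation (reliable for hindered, electron-poor enones) is a [3+2] cis-dihydroxylation that adds to the α-face of C7=C8 because the β-face is shielded by the axial C19 and C20 methyls, giving 7α-OH and 8α-OH with the C17 methyl β.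

Step 9
Reactants: 15 1α-acetoxy-7α,8α-dihydroxy-5β,8β,9β-trimethyl-4,6-dioxo-10α-H-decalin-9α-carbaldehyde
Product: 16 1α-acetoxy-8α-hydroxy-7α-isobutyryloxy-5β,8β,9β-trimethyl-4,6-dioxo-10α-H-decalin-9α-carbaldehyde
Conditions: (i-PrCO)2O, DMAP (cat.), pyridine, CH2Cl2, 0 °C
Reagents that add atoms: isobutyric anhydride, CC(C)C(=O)OC(=O)C(C)C
Why: DMAP-catalysed acylation takes place only at the secondary equatorial 7α-hydroxyl (the tertiary axial 8α-hydroxyl next to quaternary C9 is inert), so the isobutyrate is placed while no other secondary alcohol exists.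

Step 10
Reactants: 16 1α-acetoxy-8α-hydroxy-7α-isobutyryloxy-5β,8β,9β-trimethyl-4,6-dioxo-10α-H-decalin-9α-carbaldehyde; 17 4-(bromomethyl)furan-2(5H)-one
Product: 19 (11R)-1α-acetoxy-8α,11-dihydroxy-7α-isobutyryloxy-4,6-dioxo-18-nor-13-en-15,16-olide, via bromozinc dienolate 18 (not isolated)
Conditions: undivided cell, Zn anode, carbon-felt cathode, Bu4NBr (0.1 M), DMF, constant current (2.2 F per mol 17), 17 (2.5 equiv) added slowly, 40 °C; aq NH4Cl
Reagents that add atoms: none
Why: Proposed new method: cathodic two-electron cleavage of the allylic C–Br bond of 17 in the presence of Zn2+ from the sacrificial anode generates, at low stationary concentration (suppressing Wurtz dimerisation), the cross-conjugated zinc dienolate 18 that deprotonation cannot give (it leads to the aromatic 2-oxidofuran), and 18 should bond through its exocyclic γ-carbon to the non-enolisable neopentyl aldehyde because the congested α-adduct reverts by retro-aldol to the conjugated γ-adduct, while Zn2+ bridging the 8α-hydroxyl and the aldehyde oxygen in a six-membered chelate exposes the carbonyl face next to the small C20 methyl and away from ring A so that C11–C12 forms with the (11R) configuration; the closest known reactions are the electrochemical Reformatsky reaction of α-bromo esters at a sacrificial zinc anode and the thermal vinylogous Reformatsky reaction of 4-bromocrotonates.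

Step 11
Reactants: 19 (11R)-1α-acetoxy-8α,11-dihydroxy-7α-isobutyryloxy-4,6-dioxo-18-nor-13-en-15,16-olide
Product: 20 (11R)-1α-acetoxy-6β,8α,11-trihydroxy-7α-isobutyryloxy-4-oxo-18-nor-13-en-15,16-olide
Conditions: Me4NBH(OAc)3, MeCN/AcOH, −30 → 0 °C
Reagents that add atoms: none
Why: Evans–Saksena hydroxyl-directed reduction, in which the axial 8α-hydroxyl binds boron and delivers hydride to the α-face of the C6 ketone (1,3-anti diol, equatorial 6β-OH), leaving the C4 ketone, which has no β-hydroxyl, and the butenolide untouched.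

Step 12
Reactants: 20 (11R)-1α-acetoxy-6β,8α,11-trihydroxy-7α-isobutyryloxy-4-oxo-18-nor-13-en-15,16-olide
Product: 21 (11R)-1α,6β,11-triacetoxy-8α-hydroxy-7α-isobutyryloxy-4-oxo-18-nor-13-en-15,16-olide
Conditions: Ac2O, DMAP, pyridine, 40 °C
Reagents that add atoms: acetic anhydride, CC(=O)OC(C)=O
Why: DMAP-catalysed acetylation of the two secondary alcohols (C6 and C11) in one operation; the hindered tertiary C8 alcohol stays free.

Step 13
Reactants: 21 (11R)-1α,6β,11-triacetoxy-8α-hydroxy-7α-isobutyryloxy-4-oxo-18-nor-13-en-15,16-olide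
Product: 22 CNP0266716.2 (1S,5S,6S,7R,8S,9R,10R,11R)-1α,6β,11-triacetoxy-8α-hydroxy-7α-isobutyryloxy-4(18),13-dien-15,16-olide
Conditions: Zn, CH2Br2, TiCl4, THF/CH2Cl2, 0 °C → rt
Reagents that add atoms: dibromomethane, BrCBr
Why: Takai–Lombardo methylenation, whose non-basic zinc/titanium methylene reagent converts the hindered C4 ketone into the exocyclic methylene without attacking the esters or the butenolide and without epimerisation.

## Compound list

1 | (S)-5-(hydroxymethyl)dihydrofuran-2(3H)-one | OC[C@@H]1CCC(=O)O1 | starting material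
2 | (S)-5-{[(tert-butyldiphenylsilyl)oxy]methyl}dihydrofuran-2(3H)-one | CC(C)(C)[Si](OC[C@@H]1CCC(=O)O1)(c1ccccc1)c1ccccc1 | intermediate
3 | (E)-hex-4-en-3-one | CCC(=O)/C=C/C | starting material
4 | lithium (4E)-hexa-2,4-dien-3-olate (lithium dienolate of 3) | CC=C(O[Li])/C=C/C | intermediate
5 | (2S,8E)-1-[(tert-butyldiphenylsilyl)oxy]-2-hydroxy-6-methyldec-8-ene-5,7-dione | CC(C)(C)[Si](OC[C@@H](O)CCC(=O)C(C)C(=O)/C=C/C)(c1ccccc1)c1ccccc1 | intermediate
6 | (2S,8E)-1-[(tert-butyldiphenylsilyl)oxy]-6-methyl-5,7-dioxodec-8-en-2-yl acetate | CC(C)(C)[Si](OC[C@@H](OC(C)=O)CCC(=O)C(C)C(=O)/C=C/C)(c1ccccc1)c1ccccc1 | intermediate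
7 | (2S,8E)-1-hydroxy-6-methyl-5,7-dioxodec-8-en-2-yl acetate | OC[C@@H](OC(C)=O)CCC(=O)C(C)C(=O)/C=C/C | intermediate
8 | 2-(triphenylphosphoranylidene)propanal | CC(C=O)=P(c1ccccc1)(c1ccccc1)c1ccccc1 | starting material
9 | (2S,8E)-6-methyl-1,5,7-trioxodec-8-en-2-yl acetate (α-acetoxy aldehyde) | O=C[C@@H](OC(C)=O)CCC(=O)C(C)C(=O)/C=C/C | intermediate
10 | (2E,4S,10E)-2,8-dimethyl-1,7,9-trioxododeca-2,10-dien-4-yl acetate | O=C/C(C)=C/[C@@H](OC(C)=O)CCC(=O)C(C)C(=O)/C=C/C | intermediate
11 | (2E,4S,8Z,10E)-9-[(tert-butyldimethylsilyl)oxy]-2,8-dimethyl-1,7-dioxododeca-2,8,10-trien-4-yl acetate (silyl dienol ether) | O=C/C(C)=C/[C@@H](OC(C)=O)CCC(=O)/C(C)=C(/C=C/C)O[Si](C)(C)C(C)(C)C | intermediate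
12 | 1α-acetoxy-6-(tert-butyldimethylsilyloxy)-5β,8α,9β-trimethyl-4-oxo-10α-H-decal-6-ene-9α-carbaldehyde | O=C1CC[C@H](OC(C)=O)[C@@H]2[C@]1(C)C(O[Si](C)(C)C(C)(C)C)=C[C@@H](C)[C@@]2(C)C=O | intermediate
13 | 1α-acetoxy-5β,8,9β-trimethyl-4,6-dioxo-10α-H-decal-7-ene-9α-carbaldehyde | O=C1CC[C@H](OC(C)=O)[C@@H]2[C@]1(C)C(=O)C=C(C)[C@@]2(C)C=O | intermediate
14 | 7α,8α-cyclic osmate ester of 13 (pyridine ligands omitted) | O=C1CC[C@H](OC(C)=O)[C@@H]2[C@]1(C)C(=O)[C@H]3O[Os](=O)(=O)O[C@@]3(C)[C@@]2(C)C=O | intermediate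
15 | 1α-acetoxy-7α,8α-dihydroxy-5β,8β,9β-trimethyl-4,6-dioxo-10α-H-decalin-9α-carbaldehyde | O=C1CC[C@H](OC(C)=O)[C@@H]2[C@]1(C)C(=O)[C@@H](O)[C@@](C)(O)[C@@]2(C)C=O | intermediate
16 | 1α-acetoxy-8α-hydroxy-7α-isobutyryloxy-5β,8β,9β-trimethyl-4,6-dioxo-10α-H-decalin-9α-carbaldehyde | O=C1CC[C@H](OC(C)=O)[C@@H]2[C@]1(C)C(=O)[C@@H](OC(=O)C(C)C)[C@@](C)(O)[C@@]2(C)C=O | intermediate
17 | 4-(bromomethyl)furan-2(5H)-one | BrCC1=CC(=O)OC1 | starting material
18 | bromozinc 4-methylene-4,5-dihydrofuran-2-olate (bromozinc dienolate) | Br[Zn]OC1=CC(=C)CO1 | intermediate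
19 | (11R)-1α-acetoxy-8α,11-dihydroxy-7α-isobutyryloxy-4,6-dioxo-18-nor-13-en-15,16-olide | O=C1CC[C@H](OC(C)=O)[C@@H]2[C@]1(C)C(=O)[C@@H](OC(=O)C(C)C)[C@@](C)(O)[C@@]2(C)[C@@H](CC1=CC(=O)OC1)O | intermediate
20 | (11R)-1α-acetoxy-6β,8α,11-trihydroxy-7α-isobutyryloxy-4-oxo-18-nor-13-en-15,16-olide | O=C1CC[C@H](OC(C)=O)[C@@H]2[C@]1(C)[C@H](O)[C@@H](OC(=O)C(C)C)[C@@](C)(O)[C@@]2(C)[C@@H](CC1=CC(=O)OC1)O | intermediate
21 | (11R)-1α,6β,11-triacetoxy-8α-hydroxy-7α-isobutyryloxy-4-oxo-18-nor-13-en-15,16-olide | O=C1CC[C@H](OC(C)=O)[C@@H]2[C@]1(C)[C@H](OC(C)=O)[C@@H](OC(=O)C(C)C)[C@@](C)(O)[C@@]2(C)[C@@H](CC1=CC(=O)OC1)OC(C)=O | intermediate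
22 | CNP0266716.2, (1S,5S,6S,7R,8S,9R,10R,11R)-1α,6β,11-triacetoxy-8α-hydroxy-7α-isobutyryloxy-4(18),13-dien-15,16-olide | C=C1CC[C@H](OC(C)=O)[C@@H]2[C@]1(C)[C@H](OC(C)=O)[C@@H](OC(=O)C(C)C)[C@@](C)(O)[C@@]2(C)[C@@H](CC1=CC(=O)OC1)OC(C)=O | target

## Summary and risks

Total step count: 13. Longest linear sequence: 13 steps (1 → 22); compounds 3, 8 and 17 are bought.

Steps most likely to fail:

- **Step 10** (the proposed new electro-coupling; α- versus γ-attack of the dienolate and the C11 configuration are untested). The fallback uses known chemistry, sets out from 16 and returns at 19. Indium-mediated Barbier reaction of 16 with 3-chloro-2-(chloromethyl)prop-1-ene (In powder, NaI, DMF), under the same chelation control, gives the 2-(chloromethyl)allyl carbinol F1. Displacement of the allylic chloride with CH2=CHCO2Na (Bu4NI, DMF, 50 °C) gives the acrylate F2. Ring-closing metathesis with the second-generation Grubbs catalyst RuCl2(H2IMes)(PCy3)(=CHPh) in CH2Cl2 at 40 °C closes the butenolide (C13=C14) and delivers 19.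

- **Step 6** (the acyl-substituted silyloxy diene may be sluggish, and the trans/cis and facial selectivities are predicted, not proven). The fallback sets out from 10 and returns at 13 by an anionic Michael–Michael annulation. KN(SiMe3)2 (1.0 equiv, THF, −78 → −20 °C) removes only the acidic diketone proton. The diketonate adds to the enal (C5–C10), the aldehyde enolate so formed closes ring B onto the propenyl ketone (C9–C8), and Me3SiCl traps the resulting C6 enolate as the trimethylsilyl enol ether F3 (the Me3Si analogue of 12). Saegusa oxidation of F3 with Pd(OAc)2 gives 13.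

- **Step 2** (crossed Claisen on an enolisable lactone; proton transfer and cyclodehydration of the γ-hydroxy diketone can erode the yield). The fallback sets out from 2 and returns at 5. Me(MeO)NH·HCl with Me3Al opens the lactone to the hydroxy Weinreb amide F4. Et3SiCl and imidazole give the triethylsilyl ether F5. Acylation of dienolate 4 with F5 gives the 2-O-triethylsilyl diketone F6. AcOH/THF/H2O removes the triethylsilyl group while the primary TBDPS ether survives, giving 5.

## Further compounds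

F1 | step 10 | 2-(chloromethyl)allyl carbinol: 16 with 9α-CHO converted to (R)-CH(OH)CH2C(=CH2)CH2Cl | O=C1CC[C@H](OC(C)=O)[C@@H]2[C@]1(C)C(=O)[C@@H](OC(=O)C(C)C)[C@@](C)(O)[C@@]2(C)[C@@H](CC(=C)CCl)O
F2 | step 10 | acrylate: F1 with CH2Cl converted to CH2OC(=O)CH=CH2 | O=C1CC[C@H](OC(C)=O)[C@@H]2[C@]1(C)C(=O)[C@@H](OC(=O)C(C)C)[C@@](C)(O)[C@@]2(C)[C@@H](CC(=C)COC(=O)C=C)O
F3 | step 6 | 1α-acetoxy-6-(trimethylsilyloxy)-5β,8α,9β-trimethyl-4-oxo-10α-H-decal-6-ene-9α-carbaldehyde | O=C1CC[C@H](OC(C)=O)[C@@H]2[C@]1(C)C(O[Si](C)(C)C)=C[C@@H](C)[C@@]2(C)C=O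
F4 | step 2 | (S)-5-[(tert-butyldiphenylsilyl)oxy]-4-hydroxy-N-methoxy-N-methylpentanamide | CC(C)(C)[Si](OC[C@@H](O)CCC(=O)N(C)OC)(c1ccccc1)c1ccccc1
F5 | step 2 | (S)-5-[(tert-butyldiphenylsilyl)oxy]-N-methoxy-N-methyl-4-[(triethylsilyl)oxy]pentanamide | CC(C)(C)[Si](OC[C@@H](O[Si](CC)(CC)CC)CCC(=O)N(C)OC)(c1ccccc1)c1ccccc1
F6 | step 2 | (2S,8E)-1-[(tert-butyldiphenylsilyl)oxy]-6-methyl-2-[(triethylsilyl)oxy]dec-8-ene-5,7-dione | CC(C)(C)[Si](OC[C@@H](O[Si](CC)(CC)CC)CCC(=O)C(C)C(=O)/C=C/C)(c1ccccc1)c1ccccc1
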